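**Retrosynthetic overview**
1. Target acid ⇐ its methyl ester (ester hydrolysis last).
2. C19 angelate and C6 methylene ⇐ 6β,19-ether + angelic acid: one reductive acylolysis makes the ester C–O bond and opens the ether at the allylic C6–O bond (new step).
3. 6β,19-Ether ⇐ 6β-hydroxy-Δ7 ester: the key C19–O bond is made from a C–H bond of the axial 4β-methyl by alkoxyl-radical relay; the 6β-alcohol ⇐ 6-oxo-Δ7 enone ⇐ methyl labd-7-en-15-oate.
4. Side chain ⇐ C18 methyl ketone (asymmetric conjugate reduction of its enoate sets C13) ⇐ sclareol.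
5. Rings: A and B are taken intact from sclareol; the only ring made is the temporary oxolane (C19–O–C6), closed in step 7 and opened in step 8.

Assumption: (R)-DTBM-SEGPHOS is taken to give 13S in step 3 by analogy with simple (E)-β-methyl enoates; the sense is checked by correlation with the known C13-epimeric methyl 8α-hydroxylabdan-15-oates and the mirror-image ligand is used if it is reversed.

**Route**

Step 1
Reactants: 1 (−)-sclareol
Product: 4 8α-hydroxy-14,15-dinorlabdan-13-one, via tetraol 2 (not isolated), via hydroxy aldehyde 3 (not isolated)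
Conditions: K2OsO4·2H2O (1 mol %), NaIO4 (4 equiv), 2,6-lutidine, dioxane/H2O 3:1, 25 °C
Reagents that add atoms: none
Why: Lemieux–Johnson oxidation: the vinyl group is the only alkene, its 14,15-diol is cleaved by periodate and the resulting α-hydroxy aldehyde is cleaved again, so C13 ends as the methyl ketone while C5, C8, C9 and C10 are untouched.

Step 2
Reactants: 4 8α-hydroxy-14,15-dinorlabdan-13-one; 5 trimethyl phosphonoacetate
Product: 6 methyl (13E)-8α-hydroxylabd-13-en-15-oate
Conditions: 5 (1.5 equiv), NaH (1.4 equiv), THF, 0 → 50 °C; E isomer separated on silica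
Reagents that add atoms: none
Why: Horner–Wadsworth–Emmons olefination of an unhindered methyl ketone gives mainly the (E)-enoate (about 5:1), and only pure E is carried on because the alkene geometry decides the sense at C13 in step 3; the stabilised phosphonate anion is too weakly basic to deprotonate the tertiary alcohol.

Step 3
Reactants: 6 methyl (13E)-8α-hydroxylabd-13-en-15-oate
Product: 7 methyl (13S)-8α-hydroxylabdan-15-oate
Conditions: Cu(OAc)2·H2O (3 mol %), (R)-DTBM-SEGPHOS (3 mol %), (EtO)2MeSiH (3 equiv), t-BuOH (3 equiv), toluene, 0 °C; aq. NH4F work-up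
Reagents that add atoms: none
Why: Copper hydride asymmetric conjugate reduction: the ligated Cu–H delivers hydride to the β-carbon C13 of the (E)-enoate from one face under ligand control (dr expected ≥ 95:5), setting 13S, and leaves the ester and the tertiary alcohol alone.

Step 4
Reactants: 7 methyl (13S)-8α-hydroxylabdan-15-oate
Product: 8 methyl (13S)-labd-7-en-15-oate
Conditions: TsOH·H2O (10 mol %), toluene, 70 °C; AgNO3–silica chromatography
Reagents that add atoms: none
Why: Acid-catalysed E1 dehydration of the tertiary 8α-alcohol: the C8 cation loses H-7 to give the trisubstituted ring alkene as the main isomer (about 3:1 over the 8(17) and 8(9) isomers, which are removed), with C9 and C13 unchanged.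

Step 5
Reactants: 8 methyl (13S)-labd-7-en-15-oate
Product: 10 methyl (13S)-6-oxolabd-7-en-15-oate, via tert-butyl peroxide 9 (not isolated)
Conditions: Rh2(cap)4 (dirhodium tetracaprolactamate, 1 mol %), t-BuOOH (5 equiv, in decane), K2CO3 (0.5 equiv), CH2Cl2, 25 °C
Reagents that add atoms: tert-butyl hydroperoxide, CC(C)(C)OO
Why: Rh2(cap)4-catalysed allylic oxidation: the tert-butylperoxyl radical abstracts the axial allylic H-6, the only secondary allylic hydrogen, and the C6 mixed peroxide collapses to the conjugated enone, with C5 staying trans because the 5α-H ketone is the stable epimer.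

Step 6
Reactants: 10 methyl (13S)-6-oxolabd-7-en-15-oate
Product: 11 methyl (13S)-6β-hydroxylabd-7-en-15-oate
Conditions: NaBH4 (1.5 equiv), CeCl3·7H2O (1.2 equiv), MeOH, −20 °C
Reagents that add atoms: none
Why: Luche 1,2-reduction: the β-face of the C6 carbonyl is blocked by the axial C19 and C20 methyl groups, so hydride enters from the α-face and the new alcohol is 6β (axial), while the alkene and the ester are not reduced.

Step 7
Reactants: 11 methyl (13S)-6β-hydroxylabd-7-en-15-oate
Product: 14 methyl (13S)-6β,19-epoxylabd-7-en-15-oate, via hypoiodite 12 (not isolated), via iodo alcohol 13 (not isolated)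
Conditions: PhI(OAc)2 (1.5 equiv), I2 (1 equiv), cyclohexane, visible light, 25 °C
Reagents that add atoms: none
Why: Suárez hypoiodite reaction: light cleaves the O–I bond, the 6β-alkoxyl radical takes a hydrogen atom from the 1,3-diaxial C19 methyl by 1,5-transfer (the half-chair of ring B tilts the oxygen toward C4 and away from the more crowded C20), and iodination plus ring closure give the oxolane, which fixes C4 with the oxidised carbon on the β-face.

Step 8
Reactants: 14 methyl (13S)-6β,19-epoxylabd-7-en-15-oate; 15 angelic acid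
Product: 17 methyl (13S)-19-angeloyloxylabd-7-en-15-oate, via angelic anhydride 16 (not isolated)
Conditions: 15 (4 equiv), DCC (2 equiv), CH2Cl2, 0 °C, filter; then 14, Et3SiH (3 equiv), TMSOTf (10 mol %), −60 → −30 °C
Reagents that add atoms: none
Why: Proposed new method: silyl-triflate-catalysed reductive acylolysis of a bridged allylic ether — TMSOTf and anhydride 16 give an angeloyl triflate that acylates the ether oxygen (or the ether is O-silylated first and the 19-silyl ether is then acylated; both paths converge), the strained oxonium ionises only at the allylic C6–O bond because the neopentyl C19–O bond can neither ionise nor be displaced, and Et3SiH delivers hydride to the less substituted terminus C6 of the C6–C8 allyl cation from the open α-face, which restores the Δ7 alkene and leaves C19–O as the angelate with Z geometry kept since no base or nucleophilic catalyst is present; the closest known reaction types are Lewis-acid-catalysed acylative cleavage of ethers by anhydrides and ionic hydrogenation of allylic cations by silanes, not yet combined on a cyclic allylic ether, and no new stereocentre is formed.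

Step 9
Reactants: 17 methyl (13S)-19-angeloyloxylabd-7-en-15-oate
Product: 18 (13S)-19-angeloyloxylabd-7-en-15-oic acid (CNP0180171.1)
Conditions: LiOH·H2O (3 equiv), THF/H2O 3:1, 0 → 20 °C; then 1 M HCl to pH 3
Reagents that add atoms: lithium hydroxide, [Li+].[OH-]
Why: Chemoselective saponification: hydroxide attacks the unhindered methyl ester far faster than the neopentyl, α-branched, conjugated angelate, the Z double bond does not isomerise under these mild conditions, and no stereocentre is touched.

**Compound list**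
1 | (−)-sclareol, (13R)-labd-14-ene-8α,13-diol (normal labdane: H-5α, H-9α, C20 β) | CC1(C)CCC[C@]2(C)[C@@H](CC[C@@](C)(O)C=C)[C@](C)(O)CC[C@@H]12 | starting material
2 | labdane-8α,13,14,15-tetraol (C13 as in 1, both C14 epimers) | CC1(C)CCC[C@]2(C)[C@@H](CC[C@@](C)(O)C(O)CO)[C@](C)(O)CC[C@@H]12 | intermediate
3 | 8α,13-dihydroxy-15-norlabdan-14-al (C13 as in 1) | CC1(C)CCC[C@]2(C)[C@@H](CC[C@@](C)(O)C=O)[C@](C)(O)CC[C@@H]12 | intermediate
4 | 8α-hydroxy-14,15-dinorlabdan-13-one (in equilibrium with its 8,13-hemiketal) | CC1(C)CCC[C@]2(C)[C@@H](CCC(C)=O)[C@](C)(O)CC[C@@H]12 | intermediate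
5 | trimethyl phosphonoacetate | COC(=O)CP(=O)(OC)OC | starting material
6 | methyl (13E)-8α-hydroxylabd-13-en-15-oate | CC1(C)CCC[C@]2(C)[C@@H](CC/C(C)=C/C(=O)OC)[C@](C)(O)CC[C@@H]12 | intermediate
7 | methyl (13S)-8α-hydroxylabdan-15-oate | CC1(C)CCC[C@]2(C)[C@@H](CC[C@H](C)CC(=O)OC)[C@](C)(O)CC[C@@H]12 | intermediate
8 | methyl (13S)-labd-7-en-15-oate | CC1(C)CCC[C@]2(C)[C@@H](CC[C@H](C)CC(=O)OC)C(C)=CC[C@@H]12 | intermediate
9 | methyl (13S)-6-(tert-butylperoxy)labd-7-en-15-oate (both C6 epimers) | CC1(C)CCC[C@]2(C)[C@@H](CC[C@H](C)CC(=O)OC)C(C)=CC(OOC(C)(C)C)[C@@H]12 | intermediate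
10 | methyl (13S)-6-oxolabd-7-en-15-oate | CC1(C)CCC[C@]2(C)[C@@H](CC[C@H](C)CC(=O)OC)C(C)=CC(=O)[C@@H]12 | intermediate
11 | methyl (13S)-6β-hydroxylabd-7-en-15-oate | CC1(C)CCC[C@]2(C)[C@@H](CC[C@H](C)CC(=O)OC)C(C)=C[C@@H](O)[C@@H]12 | intermediate
12 | methyl (13S)-6β-(iodooxy)labd-7-en-15-oate (hypoiodite of 11) | CC1(C)CCC[C@]2(C)[C@@H](CC[C@H](C)CC(=O)OC)C(C)=C[C@@H](OI)[C@@H]12 | intermediate
13 | methyl (13S)-6β-hydroxy-19-iodolabd-7-en-15-oate | IC[C@@]1(C)CCC[C@]2(C)[C@@H](CC[C@H](C)CC(=O)OC)C(C)=C[C@@H](O)[C@@H]12 | intermediate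
14 | methyl (13S)-6β,19-epoxylabd-7-en-15-oate (oxolane bridging C19 and C6 on the β-face) | O1C[C@@]2(C)CCC[C@]3(C)[C@@H](CC[C@H](C)CC(=O)OC)C(C)=C[C@@H]1[C@@H]23 | intermediate
15 | angelic acid, (Z)-2-methylbut-2-enoic acid | C/C=C(/C)C(=O)O | starting material
16 | angelic anhydride, (Z,Z)-2-methylbut-2-enoic anhydride | C/C=C(/C)C(=O)OC(=O)C(/C)=C\C | intermediate
17 | methyl (13S)-19-[(Z)-2-methylbut-2-enoyloxy]labd-7-en-15-oate | C/C=C(/C)C(=O)OC[C@@]1(C)CCC[C@]2(C)[C@@H](CC[C@H](C)CC(=O)OC)C(C)=CC[C@@H]12 | intermediate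
18 | (4S,5R,9S,10R,13S)-19-[(Z)-2-methylbut-2-enoyloxy]labd-7-en-15-oic acid | C/C=C(/C)C(=O)OC[C@@]1(C)CCC[C@]2(C)[C@@H](CC[C@H](C)CC(=O)O)C(C)=CC[C@@H]12 | target

**Totals**
Total step count: 9. Longest linear sequence: 9 steps (from 1; 5 and 15 are bought).

**Steps most likely to fail**

Step 4 (dehydration): the 8(17) and 8(9) alkenes form alongside the Δ7 isomer and the separation needs silver nitrate–silica. Fallback: start again from 7 and eliminate under kinetic control with SOCl2/pyridine in CH2Cl2 at −78 °C, which removes a C17 proton and gives methyl (13S)-labd-8(17)-en-15-oate F1. RhCl3·3H2O (5 mol %) in EtOH at 75 °C then moves the exocyclic double bond into ring B by rhodium hydride addition and elimination, stopping at the trisubstituted alkene, and the route is rejoined at 8.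

Step 7 (hypoiodite relay): an allylic alkoxyl radical can fragment the C5–C6 bond, be oxidised back to enone 10, or attack C20 instead of C19. Fallback: from 11, Et2SiH2 with [Ir(cod)OMe]2 (0.5 mol %) gives methyl (13S)-6β-(diethylsilyloxy)labd-7-en-15-oate F2. [Rh(cod)Cl]2/Xantphos with norbornene in THF at 100 °C then silylates the δ-methyl C–H bond (a metal-centred C–H cleavage, no alkoxyl radical) and closes the six-membered oxasilinane F3. H2O2/KHCO3/KF in THF/MeOH (Tamao–Fleming oxidation) gives methyl (13S)-6β,19-dihydroxylabd-7-en-15-oate F4. PPTS in toluene at 60 °C ionises the allylic 6β-hydroxyl and the 19-hydroxyl closes the ether on the β-face, rejoining the route at 14.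

Step 8 (new reductive acylolysis): the angeloyl group could isomerise to tigloyl under the silyl triflate, and the allyl cation could lose a proton or take hydride at C8. Fallback with known chemistry: from 14, Et3SiH/BF3·OEt2 in CH2Cl2 at −40 °C (ionic hydrogenolysis of the allylic C6–O bond) gives methyl (13S)-19-hydroxylabd-7-en-15-oate F5. Deprotonation with LiN(SiMe3)2 in THF at −78 °C and acylation of the alkoxide with angelic anhydride 16 (made as in step 8) gives the angelate without Z to E isomerisation, rejoining the route at 17.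

**Further compounds**
F1 | step 4 | methyl (13S)-labd-8(17)-en-15-oate | CC1(C)CCC[C@]2(C)[C@@H](CC[C@H](C)CC(=O)OC)C(=C)CC[C@@H]12
F2 | step 7 | methyl (13S)-6β-(diethylsilyloxy)labd-7-en-15-oate | CC1(C)CCC[C@]2(C)[C@@H](CC[C@H](C)CC(=O)OC)C(C)=C[C@@H](O[SiH](CC)CC)[C@@H]12
F3 | step 7 | oxasilinane: methyl (13S)-6β,19-(diethylsilanediyloxy)labd-7-en-15-oate (ring C6–O–SiEt2–C19) | O1[Si](CC)(CC)C[C@@]2(C)CCC[C@]3(C)[C@@H](CC[C@H](C)CC(=O)OC)C(C)=C[C@@H]1[C@@H]23
F4 | step 7 | methyl (13S)-6β,19-dihydroxylabd-7-en-15-oate | OC[C@@]1(C)CCC[C@]2(C)[C@@H](CC[C@H](C)CC(=O)OC)C(C)=C[C@@H](O)[C@@H]12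
F5 | step 8 | methyl (13S)-19-hydroxylabd-7-en-15-oate | OC[C@@]1(C)CCC[C@]2(C)[C@@H](CC[C@H](C)CC(=O)OC)C(C)=CC[C@@H]12
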